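The numbers in the tables are simulated on assumed constants.

In a one-step world each partner turns one substrate into one target, so the flask planned here, with c(partner) at 0.160 M against 0.20 M of substrate, would end at 80.0 % target; that partner yield of 1 is the zero of our scale.

| setting | spring | flask |
|---|---|---|
| substrate | 0.20 M (fed, over 30 min) | 0.20 M (fed, over 30 min) |
| partner | 0.32 M | 0.160 M |
| remark | run made earlier |  |
| time |  | 6.0 d |

spring run (percent of the substrate charged)

| time / h | open intermediate / % | target / % | substrate / % |
|---|---|---|---|
| 5.00 | 11 | 29 | 47 |
| 15.0 | 3 | 54 | 22 |
| 30.0 | 6 | 65 | 8 |
| 40.0 | 1 | 68 | 6 |

(standard deviation of a reading: 1.5 percentage points)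



- the best time, 6.0 d at the latest, for open intermediate
- the amount of open intermediate, in percent of the substrate charged, at that time
- the first time at which open intermediate reaches 12 %, in the same percent

The spring run stands below that zero: its reading of 68 % target at 40.0 h is 0.136 M from 0.32 M of partner, so the partner yield, target formed per partner charged, is 0.425, less than one target per partner. This is a reading with a scatter of 1.5 percentage points, and substrate had fallen to 6 % by then, so we take it as a lower mark. Carried to the flask, it gives 34.0 % target, half of the spring reading. We want open intermediate rather than target, so we keep partner at 0.160 M and do not go back to 0.32 M. The highest spring reading of open intermediate, 11 %, is also its first, at 5.00 h, so we expect the best of the flask above that reading and put our samples before that time.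

The forecast, which gives 13 % at 0.35 d, later than the 5.00 h before which we sample, and the asked level at 4 h, reasons that “Partner then runs out, leaving I nearly frozen just below its peak.”

The flask reaches its best, 16.5 %, at 0.0667 d, having passed the asked level at 0.703 h, and at that best time partner stands at 13.3 % of its own charge.

    partner → decomposed reagent (k = 1.70 × 10⁻⁴ /s)
    partner → second intermediate (k = 1.80 × 10⁻⁴ /s)
    open intermediate + second intermediate → target (k = 0.00120 /M/s)
    substrate ⇌ open intermediate (K = 0.300, k = 1.20 × 10⁻⁴ /s)
    2 open intermediate → homo product (k = 0.00110 /M/s)

At 6.00 d the flask holds 40.7 % target with 0 % left of partner, the limiting reagent, so its partner yield is 0.509, higher than the 0.425 read from the spring run. With that yield a neighbour flask, like this one but charged with 0.064 M of partner, comes to 16.3 % target, and at 6.00 d that neighbour holds 16.4 %.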